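Leave the catalyst aside and keep books on the coupling partner, the limiting reagent, whose 23.1 mM falls short of the 42.0 mM of both substrates together.

| setting | green | grey | gamma | zeta | delta |
|---|---|---|---|---|---|
| left-handed substrate | 21 mM | 21 mM | 21 mM | 21 mM | 21 mM |
| right-handed substrate | 21 mM | 21 mM | 21 mM | 21 mM | 21 mM |
| coupling partner | 23.1 mM | 23.1 mM | 23.1 mM | 23.1 mM | 23.1 mM |
| free catalyst | 0.67 mM | 1.1 mM | 0.48 mM | 0.48 mM | 0.48 mM |
| temperature | 88 °C | 104 °C | 95 °C | 80 °C | 110 °C |
| remark | run made earlier | run made earlier |  |  |  |
| time |  |  | 20 min | 20 min | 20 min |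

| run | time / min | left-handed product / % | right-handed product / % | left-handed substrate / % |
|---|---|---|---|---|
| green | 3.00 | 24.7 | 20.0 | 10.0 |
| green | 6.00 | 25.6 | 25.3 | 6.1 |
| green | 10.0 | 26.4 | 25.0 | 5.4 |
| green | 12.0 | 25.6 | 25.8 | 6.7 |
| green | 15.0 | 25.7 | 26.3 | 5.3 |
| green | 20.0 | 25.7 | 22.7 | 5.3 |
| grey | 1.00 | 20.7 | 19.5 | 14.6 |
| grey | 1.50 | 23.7 | 21.0 | 10.1 |
| grey | 2.50 | 23.8 | 22.9 | 8.0 |
| grey | 5.00 | 24.8 | 24.3 | 6.2 |
| grey | 8.00 | 26.3 | 26.0 | 6.3 |
| grey | 12.0 | 26.3 | 27.3 | 2.9 |

(scatter of a reading: 1 percentage point)

- free catalyst is single-handed; left-handed substrate and right-handed substrate are mirror images of each other, charged as a racemate, each of them at the stated concentration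
- the numbers in the tables scatter by 1 percentage point (one standard deviation)
- reactions considered so far: free catalyst + left-handed substrate <-> catalyst intermediate A; free catalyst + right-handed substrate <-> catalyst intermediate B; coupling partner + catalyst intermediate A -> free catalyst + left-handed product; coupling partner + catalyst intermediate B -> free catalyst + right-handed product; left-handed product <-> right-handed product; 2 free catalyst <-> resting dimer; coupling partner <-> dormant form

1. the flask that comes out highest in share of left-handed product in all that became left-handed product or right-handed product, or "all alike" when all lie within 1.5 percentage points (gamma / zeta / delta / all alike)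
2. share of left-handed product in all that became left-handed product or right-handed product, gamma
3. share of left-handed product in all that became left-handed product or right-handed product, zeta
4. share of left-handed product in all that became left-handed product or right-handed product, delta

Open the ledger on the first green row, at 3.00 min, counting in percent of both substrates charged. Left-handed substrate began at half of that count and reads 10.0%, so 40 percentage points went the left-handed way; the green catalyst, 1.60% of that charge, can hold back little. The products together read 45 points, each of them one coupling partner spent out of the 55.0% charged on this count, which leaves 4.7 points for the right-handed way. On these readings the green flask has made a left excess of 35 points, but the products show 4.7 points. The green books close if 15 points crossed from left-handed to right-handed product.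

Suppose the whole excess was made at the start. You then get 1.03 min as the excess half-life, the time that halves the left-minus-right excess. Later making would make it shorter, so this reading is an upper estimate, with the scatter of a small difference. Grey's first row, equally reckoned, gives a rougher 0.214 min.

Zeta lies half as far below green as grey lies above it, so I take 2.26 min for zeta. Its 20 min then holds 8.85 half-lives, and my share for zeta is 50.1%.

The forecast sets zeta higher than my figure: 50.2% for gamma, 50.8% for zeta, 50% for delta, so all alike, on the grounds that “selectivity is lost once racemisation outruns coupling”.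

The flasks give all alike: 50.1% for gamma, 50.2% for zeta, 50.0% for delta.

    free catalyst + left-handed substrate ⇌ catalyst intermediate A (K = 150 M⁻¹, k = 58.0 M⁻¹ s⁻¹, Ea = 37.0 kJ mol⁻¹, ΔH = −40.0 kJ mol⁻¹)
    free catalyst + right-handed substrate ⇌ catalyst intermediate B (K = 18.0 M⁻¹, k = 140 M⁻¹ s⁻¹, Ea = 43.0 kJ mol⁻¹, ΔH = −37.0 kJ mol⁻¹)
    coupling partner + catalyst intermediate A → free catalyst + left-handed product (k = 45.0 M⁻¹ s⁻¹, Ea = 49.0 kJ mol⁻¹)
    coupling partner + catalyst intermediate B → free catalyst + right-handed product (k = 19.0 M⁻¹ s⁻¹, Ea = 37.0 kJ mol⁻¹)
    left-handed product ⇌ right-handed product (k = 0.00300 s⁻¹, Ea = 103 kJ mol⁻¹)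
    2 free catalyst ⇌ resting dimer, settled at all times (K = 630 M⁻¹, ΔH = 7.00 kJ mol⁻¹)
    coupling partner ⇌ dormant form (K = 1.80, k = 5.90 × 10⁻⁴ s⁻¹, Ea = 114 kJ mol⁻¹, ΔH = 3.00 kJ mol⁻¹)
    (constants at 80 °C)

In delta, half the left-handed coupling up to the asked time is done by 0.687 min, while the product pair, by its own step, relaxes with a half-life of 0.124 min, which is shorter than that and shorter than the 20 min. Now take delta with 39 mM of coupling partner, hotter than green: your 1.03 min fits 19.4 times into its time, so expect an even share. It gives 49.9%, with 35.7% left-handed and 35.8% right-handed product.

The earlier runs and the new flask are calculated on assumed constants; the scatter is artificial.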